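**Plan**
- Retrosynthesis: first restore the O-alkyl groups at O5 and O7 (isopropyl) and O5'' (methyl). Then cut C8a–O1 and C8a''–O1'' together, which opens both rings C to a biaryl bis(1,3-diketone). Then cut C2–C3/C2''–C3'' (Claisen), C4–C4a/C4''–C4a'' (acetylation), and last the C6–C8'' biaryl bond.
- Enabling feature: in each flavone unit O1 is bound to C8a. This ring A carbon lies ortho to the C4 ketone on C4a and meta to the oxygens on C5 and C7. A fluorine on C8a is therefore activated for displacement, and it marks which of the two carbons flanking C4a becomes the ring-oxygen carbon. That fixes the 6-linkage of unit 1 and the 8''-linkage of unit 2.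
- Forward order: all four benzene rings are bought. C6–C8'' is made first by Suzuki coupling, both acetyl groups and then both anisoyl groups are added, both rings C close in one flask, and BCl3 removes three O-alkyl groups.
- Both rings A come from 1-fluoro-3,5-dimethoxybenzene. Unit 2 is iodinated next to fluorine (para to OMe). Unit 1 is functionalised between its two oxygens by resorcinol iodination, not by lithiation, because fluorine would steer a base to its own ortho carbon.
- Stereochemistry: the target has no stereocentre. The hindered C6–C8'' axis is formed without control.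

Key step: step 9

Assumption: the target string fixes no configuration at the C6–C8'' axis, so the compound is prepared as the racemate with respect to that axis.

**Step 1**
Reactants: 1 1-fluoro-3,5-dimethoxybenzene
Product: 2 5-fluorobenzene-1,3-diol
Conditions: BBr3, CH2Cl2, −78 °C to rt; then H2O
Reagents that add atoms: none
Why: Lewis acid ether cleavage, in which BBr3 binds each methoxy oxygen and bromide removes the methyl group by SN2 while the C–F bond stays inert.

**Step 2**
Reactants: 2 5-fluorobenzene-1,3-diol
Product: 3 5-fluoro-2-iodobenzene-1,3-diol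
Conditions: I2, NaHCO3, H2O/THF, 0 °C to rt
Reagents that add atoms: iodine, II
Why: Electrophilic aromatic iodination of resorcinols in aqueous bicarbonate is known to go to the carbon between the two hydroxyls (resorcinol, orcinol and olivetol behave this way), and here that carbon is also para to fluorine whereas C4 and C6 are ortho to it and inductively deactivated.

**Step 3**
Reactants: 3 5-fluoro-2-iodobenzene-1,3-diol; 4 2-bromopropane
Product: 5 5-fluoro-2-iodo-1,3-diisopropoxybenzene
Conditions: K2CO3, DMF, 60 °C
Reagents that add atoms: 2-bromopropane 4, CC(C)Br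
Why: Double Williamson ether synthesis, in which excess bromide offsets its loss by elimination and neither the unactivated C–F bond nor the C–I bond reacts with carbonate.

**Step 4**
Reactants: 5 5-fluoro-2-iodo-1,3-diisopropoxybenzene
Product: 7 2-(4-fluoro-2,6-diisopropoxyphenyl)-4,4,5,5-tetramethyl-1,3,2-dioxaborolane, via arylmagnesium chloride 6 (not isolated)
Conditions: iPrMgCl·LiCl, THF, 0 °C to rt; then iPrOBpin, 0 °C to rt; then dilute HCl
Reagents that add atoms: 2-isopropoxy-4,4,5,5-tetramethyl-1,3,2-dioxaborolane, CC(C)OB1OC(C)(C)C(C)(C)O1; isopropylmagnesium chloride, CC(C)[Mg]Cl (magnesium and chlorine of 6 only)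
Why: Iodine–magnesium exchange, helped by the two chelating ortho alkoxy groups, places the metal exactly where the iodine was (para to fluorine, so no aryne can form), and the Grignard reagent is trapped by borylation with the alkoxyboronate.

**Step 5**
Reactants: 1 1-fluoro-3,5-dimethoxybenzene
Product: 8 1-fluoro-2-iodo-3,5-dimethoxybenzene
Conditions: N-iodosuccinimide (1 equiv), MeCN, 0 °C to rt, dark
Reagents that add atoms: N-iodosuccinimide, O=C1CCC(=O)N1I
Why: Electrophilic aromatic iodination of methoxyarenes with N-iodosuccinimide in MeCN goes para to a methoxy group, which here is the carbon between F and OMe, while the carbon between the two methoxy groups is only ortho-activated and more shielded.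

**Step 6**
Reactants: 7 2-(4-fluoro-2,6-diisopropoxyphenyl)-4,4,5,5-tetramethyl-1,3,2-dioxaborolane; 8 1-fluoro-2-iodo-3,5-dimethoxybenzene
Product: 9 2',4-difluoro-2,6-diisopropoxy-4',6'-dimethoxybiphenyl
Conditions: Pd(OAc)2 (cat.), SPhos, K3PO4, toluene/H2O, 100 °C
Reagents that add atoms: none
Why: Suzuki–Miyaura coupling, in which the aryl iodide adds readily to zerovalent palladium and the bulky, electron-rich biarylphosphine is the established ligand type for biaryls with four ortho substituents, one of which is only fluorine here.

**Step 7**
Reactants: 9 2',4-difluoro-2,6-diisopropoxy-4',6'-dimethoxybiphenyl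
Product: 10 3,3'-diacetyl-2',4-difluoro-2,6-diisopropoxy-4',6'-dimethoxybiphenyl
Conditions: AcOH, (CF3CO)2O, H3PO4 (cat.), CH2Cl2, 0 to 40 °C
Reagents that add atoms: acetic acid, CC(=O)O
Why: Friedel–Crafts acylation with the mixed anhydride made in situ needs no metal halide and is known to spare aryl isopropyl ethers; each ring reacts para to one alkoxy group and ortho to the other, next to fluorine, which is the only kind of free site in unit 1 and is preferred in unit 2 over the carbon wedged between two methoxy groups.

**Step 8**
Reactants: 10 3,3'-diacetyl-2',4-difluoro-2,6-diisopropoxy-4',6'-dimethoxybiphenyl; 11 methyl 4-methoxybenzoate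
Product: 12 1,1'-(2',4-difluoro-2,6-diisopropoxy-4',6'-dimethoxybiphenyl-3,3'-diyl)bis[3-(4-methoxyphenyl)propane-1,3-dione]
Conditions: LiN(SiMe3)2 (5 equiv), 11 (3 equiv), THF, −78 to 45 °C; then 1 M HCl, 0 °C
Reagents that add atoms: methyl 4-methoxybenzoate 11, COC(=O)c1ccc(OC)cc1
Why: Double crossed Claisen condensation of methyl ketone enolates with a non-enolisable ester, driven by deprotonation of each diketone, while the tight lithium chelate holds both oxygens away from C–F so that ring closure should not start early.

**Step 9**
Reactants: 12 1,1'-(2',4-difluoro-2,6-diisopropoxy-4',6'-dimethoxybiphenyl-3,3'-diyl)bis[3-(4-methoxyphenyl)propane-1,3-dione]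
Product: 14 5,7-diisopropoxy-5'',7'',4',4'''-tetramethoxy-6,8''-biflavone, via half-closed fluoro diketone 13 (not isolated)
Conditions: K2CO3 (5 equiv), anhydrous DMF, 100 °C
Reagents that add atoms: none
Why: K2CO3 turns each 1,3-diketone into a potassium enolate that is loose enough in DMF to rotate about C3–C4 and bring the oxygen on C2 over C8a; addition there gives a Meisenheimer anion whose charge lies on C4a, C6 and C8 and drains from C4a into the C4 ketone, and loss of fluoride restores ring A. This is the known base-mediated cyclisation of 1-(2-fluoroaryl)-1,3-diketones to flavones, an intramolecular SNAr O-arylation, run here twice in one flask. Each ring C closes as a six-membered ring by addition–elimination at an sp2 carbon (formally 6-endo-trig, since the charge leaves through the ring bond C8a–C4a), and unit 1 probably closes first because its fluorine has only H8 as outer neighbour, which gives 13 on the way. The oxygens on C5 and C7 are meta to C8a, so they feed no electron density into the attacked carbon and sit on uncharged carbons of the anion, but they weaken the C4 ketone as an acceptor, which is why heating is planned. Two selectivities are needed: O- over C-attack, secured because attack through C3 would require a four-membered ring, and C8a over C5 as the site of substitution, secured because fluorine accelerates the rate-limiting addition and leaves far better than isopropoxide or methoxide. No stereocentre is formed and the C6–C8'' axis stays racemic.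

**Step 10**
Reactants: 14 5,7-diisopropoxy-5'',7'',4',4'''-tetramethoxy-6,8''-biflavone
Product: 15 5,7,5''-trihydroxy-7'',4',4'''-trimethoxy-6,8''-biflavone (target)
Conditions: BCl3 (10 equiv), CH2Cl2, −78 °C to rt; then H2O
Reagents that add atoms: none
Why: Selective Lewis acid dealkylation, in which BCl3 cleaves aryl isopropyl ethers through the stabilised secondary cation and removes only the methyl ether that can chelate boron to a peri carbonyl (O5''), so the methyl ethers on O7'', O4' and O4''' should remain.

**Compound list**
1 | 1-fluoro-3,5-dimethoxybenzene | COc1cc(F)cc(OC)c1 | starting material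
2 | 5-fluorobenzene-1,3-diol | Oc1cc(F)cc(O)c1 | intermediate
3 | 5-fluoro-2-iodobenzene-1,3-diol (iodine between the hydroxyls, para to fluorine) | Oc1cc(F)cc(O)c1I | intermediate
4 | 2-bromopropane | CC(C)Br | starting material
5 | 5-fluoro-2-iodo-1,3-diisopropoxybenzene | CC(C)Oc1cc(F)cc(OC(C)C)c1I | intermediate
6 | (4-fluoro-2,6-diisopropoxyphenyl)magnesium chloride | CC(C)Oc1cc(F)cc(OC(C)C)c1[Mg]Cl | intermediate
7 | 2-(4-fluoro-2,6-diisopropoxyphenyl)-4,4,5,5-tetramethyl-1,3,2-dioxaborolane | CC(C)Oc1cc(F)cc(OC(C)C)c1B1OC(C)(C)C(C)(C)O1 | intermediate
8 | 1-fluoro-2-iodo-3,5-dimethoxybenzene (iodine between F and OMe) | COc1cc(F)c(I)c(OC)c1 | intermediate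
9 | 2',4-difluoro-2,6-diisopropoxy-4',6'-dimethoxybiphenyl | COc1cc(F)c(-c2c(OC(C)C)cc(F)cc2OC(C)C)c(OC)c1 | intermediate
10 | 3,3'-diacetyl-2',4-difluoro-2,6-diisopropoxy-4',6'-dimethoxybiphenyl (each acetyl between a fluorine and an alkoxy group; racemic axis) | CC(=O)c1c(F)cc(OC(C)C)c(-c2c(OC)cc(OC)c(C(C)=O)c2F)c1OC(C)C | intermediate
11 | methyl 4-methoxybenzoate | COC(=O)c1ccc(OC)cc1 | starting material
12 | 1,1'-(2',4-difluoro-2,6-diisopropoxy-4',6'-dimethoxybiphenyl-3,3'-diyl)bis[3-(4-methoxyphenyl)propane-1,3-dione] | COc1ccc(C(=O)CC(=O)c2c(F)cc(OC(C)C)c(-c3c(OC)cc(OC)c(C(=O)CC(=O)c4ccc(OC)cc4)c3F)c2OC(C)C)cc1 | intermediate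
13 | half-closed compound: 5,7-diisopropoxy-4'-methoxyflavone carrying at C6 the 2-fluoro-4,6-dimethoxyphenyl ring with its 3-(4-methoxyphenyl)-1,3-dioxopropyl chain at C3 of that ring | COc1ccc(-c2cc(=O)c3c(OC(C)C)c(-c4c(OC)cc(OC)c(C(=O)CC(=O)c5ccc(OC)cc5)c4F)c(OC(C)C)cc3o2)cc1 | intermediate
14 | 5,7-diisopropoxy-5'',7'',4',4'''-tetramethoxy-6,8''-biflavone | COc1ccc(-c2cc(=O)c3c(OC(C)C)c(-c4c(OC)cc(OC)c5c(=O)cc(-c6ccc(OC)cc6)oc45)c(OC(C)C)cc3o2)cc1 | intermediate
15 | 5,7,5''-trihydroxy-7'',4',4'''-trimethoxy-6,8''-biflavone | COc1ccc(-c2cc(=O)c3c(O)c(-c4c(OC)cc(O)c5c(=O)cc(-c6ccc(OC)cc6)oc45)c(O)cc3o2)cc1 | target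

**Step count**
Total step count: 10.
Longest linear sequence: 9 (steps 1, 2, 3, 4, 6, 7, 8, 9, 10).

**Steps most likely to fail**

**Step 6.**
- Risk: transmetalation from a boron atom flanked by two isopropoxy groups may be slower than protodeboronation in the hot aqueous base. Reductive elimination to a biaryl with four ortho substituents may also lag behind hydrodehalogenation of the iodide.
- Fallback: this sets out from 5 and changes the transmetalating metal. The iodine–magnesium exchange of step 4 gives 6, and ZnCl2 in THF converts it into (4-fluoro-2,6-diisopropoxyphenyl)zinc chloride F1. F1 is joined to 8 by Negishi coupling with Pd2(dba)3 and RuPhos in THF at 65 °C. No water or base is present, so protodemetalation is shut off. The sequence rejoins the route at 9.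

**Step 7.**
- Risk: the acid medium may strip the isopropyl group that ends up next to the new ketone. Some attack may occur at the carbon between the two methoxy groups of unit 2. The reaction may also stop after one ring has been acylated.
- Fallback: this sets out from 9 and builds the acetyl groups at a lower oxidation level. Double Vilsmeier–Haack formylation (POCl3, DMF, 0 to 70 °C) is harmless to alkyl aryl ethers and strongly para-directed. It should give 2',4-difluoro-2,6-diisopropoxy-4',6'-dimethoxybiphenyl-3,3'-dicarbaldehyde F2. MeMgBr in THF at −78 to 0 °C adds to both aldehydes to give the bis(1-hydroxyethyl) compound F3 as a mixture of diastereomers. Dess–Martin periodinane in CH2Cl2 oxidises all of these to the same diketone, so the sequence rejoins the route at 10.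

**Step 9.**
- Risk: the C4 carbonyl is part of a charged diketonate and is fed by two alkoxy donors, so it may activate C8a too weakly. Closure may then stall, above all in unit 2 where the fluorine is buttressed by the neighbouring aryl ring. At the temperature then needed, the diketone chains may fragment by retro-Claisen cleavage.
- Fallback: this sets out from 12 and adds a removable third acceptor to each chain. Magnesium-mediated C-acylation (4-methoxybenzoyl chloride, MgCl2, Et3N, MeCN, 0 °C to rt) gives the bis(triketone) F4. In F4 the enolate charge rests mainly on the two anisoyl carbonyls, so the 2-fluoroaroyl ketone is a freer acceptor.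
- K2CO3 in DMF at moderate temperature should then close both rings through either of the equivalent anisoyl oxygens, by the tandem acylation–SNAr manifold known for 2-fluorobenzoyl tricarbonyl compounds. This gives the 3,3''-bis(4-methoxybenzoyl) biflavone F5.
- Brief heating of F5 with K2CO3 in aqueous ethanol removes the 3-aroyl groups, as in the last stage of an Allan–Robinson flavone synthesis. The sequence rejoins the route at 14.

**Further compounds**
F1 | step 6 | (4-fluoro-2,6-diisopropoxyphenyl)zinc chloride | CC(C)Oc1cc(F)cc(OC(C)C)c1[Zn]Cl
F2 | step 7 | 2',4-difluoro-2,6-diisopropoxy-4',6'-dimethoxybiphenyl-3,3'-dicarbaldehyde | O=Cc1c(F)cc(OC(C)C)c(-c2c(OC)cc(OC)c(C=O)c2F)c1OC(C)C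
F3 | step 7 | 1,1'-(2',4-difluoro-2,6-diisopropoxy-4',6'-dimethoxybiphenyl-3,3'-diyl)diethanol (mixture of diastereomers) | CC(O)c1c(F)cc(OC(C)C)c(-c2c(OC)cc(OC)c(C(C)O)c2F)c1OC(C)C
F4 | step 9 | bis(triketone): 12 with a 4-methoxybenzoyl group on the central carbon of each diketone chain | COc1ccc(cc1)C(=O)C(C(=O)c1ccc(OC)cc1)C(=O)c1c(F)cc(OC(C)C)c(c1OC(C)C)-c1c(OC)cc(OC)c(c1F)C(=O)C(C(=O)c1ccc(OC)cc1)C(=O)c1ccc(OC)cc1
F5 | step 9 | 3,3''-bis(4-methoxybenzoyl)-5,7-diisopropoxy-5'',7'',4',4'''-tetramethoxy-6,8''-biflavone | COc1ccc(-c2c(C(=O)c7ccc(OC)cc7)c(=O)c3c(OC(C)C)c(-c4c(OC)cc(OC)c5c(=O)c(C(=O)c7ccc(OC)cc7)c(-c6ccc(OC)cc6)oc45)c(OC(C)C)cc3o2)cc1
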